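Ring A = terminal guaiacyl ring; ring B = benzo ring of the dihydrobenzofuran; ring C = its furan ring (O1, C2, C3); ring D = guaiacyl ring on C2; b1-b4 = the four-carbon chain from ring A (b1) to ring B (b4), with CH2OH on b2 and on b3.
Retrosynthesis: ring C is opened at C2-C3 (carbene C-H insertion), then C3-ring B (acetate arylation) and O1-C2 (phenol etherification) are cut; next the b2-CH2OH and b3-CH2OH bonds (two boron-to-carbon 1,2-shifts); last the b2=b3 alkene (metathesis of two eugenol ethers).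
Forward: chain b1-b4 is joined by cross-metathesis, both CH2OH carbons are inserted in one operation, ring D is hung on the ring B oxygen, and ring C, the only ring made, closes last.
Enabling feature: b2 and b3 carry identical CH2OH groups in a threo, C2-type relation between two eugenol-type benzylic CH2 groups (b1 on ring A, b4 on ring B), which is what a syn double functionalisation of the (E)-b2=b3 alkene of a tail-to-tail eugenol dimer delivers.
Stereochemistry: b2/b3 (R,R) from ligand-controlled syn diboration and stereoretentive homologation; C2 (S) from the chiral dirhodium catalyst in the C-H insertion; C3 (R) from base equilibration to the trans-2,3 ring.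

Key step: step 4

Assumption: (S)-Quinap is taken as the enantiomer leading to the (2R,3R)-bis(boronate) and the (R)-tert-leucine-derived dirhodium catalyst as the one leading to (2S) at the furan carbon; each sense would be confirmed on a simple model and the mirror-image ligand used if it proves opposite.

Step 1
Reactants: 1 eugenol
Product: 2 4-allyl-1-(benzyloxy)-2-methoxybenzene
Conditions: BnBr, K2CO3, acetone, reflux
Reagents that add atoms: benzyl bromide, BrCc1ccccc1
Why: Williamson etherification of the phenoxide; the allyl group is inert to K2CO3 and the benzyl ether should last until the final hydrogenolysis.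

Step 2
Reactants: 1 eugenol
Product: 3 (4-allyl-2-methoxyphenoxy)triisopropylsilane
Conditions: TIPSCl, imidazole, DMF, rt
Reagents that add atoms: triisopropylsilyl chloride, CC(C)[Si](Cl)(C(C)C)C(C)C
Why: Imidazole-promoted O-silylation of the phenol; the bulky aryl silyl ether should tolerate n-BuLi at -78 °C and brief alkaline peroxide yet leave with fluoride beside benzyl ethers and acetates, which later distinguishes ring B from ring A.

Step 3
Reactants: 2 4-allyl-1-(benzyloxy)-2-methoxybenzene; 3 (4-allyl-2-methoxyphenoxy)triisopropylsilane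
Product: 4 (E)-1-(4-benzyloxy-3-methoxyphenyl)-4-(3-methoxy-4-triisopropylsilyloxyphenyl)but-2-ene
Conditions: second-generation Grubbs catalyst RuCl2(=CHPh)(H2IMes)(PCy3) (3 mol %), 1,4-benzoquinone (10 mol %), 2 in threefold excess, CH2Cl2, 40 °C, argon sweep; chromatography on AgNO3-impregnated silica
Reagents that add atoms: none
Why: Olefin cross-metathesis of two electronically equal allylarenes releases ethylene and under thermodynamic control should favour the (E)-alkene; excess 2 drives 3 into the cross product, benzoquinone suppresses ruthenium hydride double-bond migration, the homodimers are returned to the same reaction, and the minor Z isomer is removed on silver nitrate silica because only the E isomer leads to the threo diol.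

Step 4
Reactants: 4 (E)-1-(4-benzyloxy-3-methoxyphenyl)-4-(3-methoxy-4-triisopropylsilyloxyphenyl)but-2-ene; 5 bromochloromethane
Product: 9 (2R,3R)-2-(4-benzyloxy-3-methoxybenzyl)-3-(3-methoxy-4-triisopropylsilyloxybenzyl)butane-1,4-diol, via vicinal bis(catecholboronate) 6 (not isolated), via vicinal bis(pinacolboronate) 7 (not isolated), via bis(pinacolboronylmethyl) homologue 8 (not isolated)
Conditions: Rh(acac)(nbd) (5 mol %), (S)-Quinap (5 mol %), B2(cat)2 (1.2 equiv), THF, rt; pinacol, rt, short silica plug; 5 (5 equiv), n-BuLi (4.5 equiv), THF, -78 °C to rt; 30% H2O2, 2 M NaOH, 0 °C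
Reagents that add atoms: hydrogen peroxide, OO; bis(catecholato)diboron, c1ccc2c(c1)OB(O2)B1Oc2ccccc2O1 (its atoms stay only in 6 to 8); pinacol, CC(C)(O)C(C)(C)O (its atoms stay only in 7 and 8)
Why: The B-B bond of B2(cat)2 adds oxidatively to the Quinap-bound monovalent rhodium centre, the alkene inserts into a Rh-B bond and C-B reductive elimination delivers both boryl groups to the same face, so the (E)-alkene can only give the threo bis(boronate) 6 (no ring is closed anywhere in the step). After exchange to the pinacol esters 7, each boron binds LiCH2Cl (from Br/Li exchange on 5) as an ate complex and the secondary carbon migrates to CH2 with loss of chloride and retention of configuration, which makes the b2-CH2 and b3-CH2 bonds of 8; alkaline H2O2 then oxidises only the new primary C-B bonds. The closest known reactions are the rhodium-Quinap enantioselective diboration of trans-1,2-disubstituted alkenes and the Matteson chloromethyllithium homologation of secondary pinacol boronates, including double homologation of vicinal bis(boronates) to 1,4-diols. Both new stereocentres (b2 and b3, R,R) take their absolute configuration from the alkene face exposed by the chiral P,N ligand and their relative configuration from the syn addition, and both should pass unchanged through the stereoretentive 1,2-shifts and the oxidation. The selectivity needed is enantioface selection on an alkene without a directing group; the substrate helps because its two ends differ only in remote O-protecting groups, so either binding orientation gives the same product, and because the ate complexes form at -78 °C where surplus carbenoid decomposes before it can homologate a primary boronate a second time.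

Step 5
Reactants: 9 (2R,3R)-2-(4-benzyloxy-3-methoxybenzyl)-3-(3-methoxy-4-triisopropylsilyloxybenzyl)butane-1,4-diol
Product: 10 (2R,3R)-2-(4-benzyloxy-3-methoxybenzyl)-3-(3-methoxy-4-triisopropylsilyloxybenzyl)butane-1,4-diyl diacetate
Conditions: Ac2O, pyridine, DMAP (cat.), CH2Cl2, rt
Reagents that add atoms: acetic anhydride, CC(=O)OC(C)=O
Why: DMAP-catalysed acylation of both primary alcohols; the acetates mask the diol against the Mitsunobu step and against O-H insertion of the rhodium carbene and come off later in the methoxide step without a separate operation.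

Step 6
Reactants: 10 (2R,3R)-2-(4-benzyloxy-3-methoxybenzyl)-3-(3-methoxy-4-triisopropylsilyloxybenzyl)butane-1,4-diyl diacetate
Product: 11 (2R,3R)-2-(4-benzyloxy-3-methoxybenzyl)-3-(4-hydroxy-3-methoxybenzyl)butane-1,4-diyl diacetate
Conditions: TBAF (1.1 equiv), AcOH (1.1 equiv), THF, 0 °C
Reagents that add atoms: none
Why: Fluorodesilylation of the aryl Si-O bond; acetic acid buffers the phenoxide so that the acetates neither migrate nor cleave, and the benzyl ethers are inert.

Step 7
Reactants: 11 (2R,3R)-2-(4-benzyloxy-3-methoxybenzyl)-3-(4-hydroxy-3-methoxybenzyl)butane-1,4-diyl diacetate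
Product: 12 (2R,3R)-2-(4-benzyloxy-3-methoxybenzyl)-3-(4-hydroxy-3-iodo-5-methoxybenzyl)butane-1,4-diyl diacetate
Conditions: NIS (1.05 equiv), DMF, 0 °C to rt, dark
Reagents that add atoms: N-iodosuccinimide, O=C1CCC(=O)N1I
Why: Electrophilic aromatic iodination directed by the free phenol to its only open ortho position (the other ortho carbon bears OMe, the para carbon the chain), while the ether-only ring A should not react with NIS in the absence of acid.

Step 8
Reactants: 12 (2R,3R)-2-(4-benzyloxy-3-methoxybenzyl)-3-(4-hydroxy-3-iodo-5-methoxybenzyl)butane-1,4-diyl diacetate; 13 4-benzyloxy-3-methoxybenzyl alcohol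
Product: 14 (2R,3R)-2-(4-benzyloxy-3-methoxybenzyl)-3-[4-(4-benzyloxy-3-methoxybenzyloxy)-3-iodo-5-methoxybenzyl]butane-1,4-diyl diacetate
Conditions: PPh3, DIAD, THF, 0 °C to rt
Reagents that add atoms: none
Why: Mitsunobu etherification, in which the acidic iodophenol is O-alkylated by the phosphonium-activated primary benzylic alcohol under neutral conditions that leave acetates, aryl iodide and benzyl ethers untouched; this forms the O1-C2 bond and no stereocentre is involved.

Step 9
Reactants: 14 (2R,3R)-2-(4-benzyloxy-3-methoxybenzyl)-3-[4-(4-benzyloxy-3-methoxybenzyloxy)-3-iodo-5-methoxybenzyl]butane-1,4-diyl diacetate; 15 methyl bromoacetate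
Product: 16 methyl 2-{5-[(2R,3R)-4-acetoxy-2-(acetoxymethyl)-3-(4-benzyloxy-3-methoxybenzyl)butyl]-2-(4-benzyloxy-3-methoxybenzyloxy)-3-methoxyphenyl}acetate
Conditions: BrZnCH2CO2Me (from 15, Zn dust, cat. TMSCl, THF), Pd2(dba)3 (2.5 mol %), XPhos (10 mol %), THF, 60 °C
Reagents that add atoms: none
Why: Negishi-type arylation of a Reformatsky reagent (oxidative addition of the aryl iodide to zerovalent palladium, transmetallation of the zinc ester enolate, reductive elimination) forms the ring B-C3 bond, and the mild zinc reagent should spare the acetates and the acid-sensitive benzylic aryl ether.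

Step 10
Reactants: 16 methyl 2-{5-[(2R,3R)-4-acetoxy-2-(acetoxymethyl)-3-(4-benzyloxy-3-methoxybenzyl)butyl]-2-(4-benzyloxy-3-methoxybenzyloxy)-3-methoxyphenyl}acetate
Product: 17 methyl 2-diazo-2-{5-[(2R,3R)-4-acetoxy-2-(acetoxymethyl)-3-(4-benzyloxy-3-methoxybenzyl)butyl]-2-(4-benzyloxy-3-methoxybenzyloxy)-3-methoxyphenyl}acetate
Conditions: p-ABSA (1.3 equiv), DBU (1.5 equiv), MeCN, 0 °C to rt
Reagents that add atoms: 4-acetamidobenzenesulfonyl azide, CC(=O)Nc1ccc(cc1)S(=O)(=O)N=[N+]=[N-]
Why: Regitz diazo transfer, in which DBU removes the most acidic proton (the arylacetate α-CH2) and the enolate takes N2 from the sulfonyl azide; the acetates are not enolised under these conditions.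

Step 11
Reactants: 17 methyl 2-diazo-2-{5-[(2R,3R)-4-acetoxy-2-(acetoxymethyl)-3-(4-benzyloxy-3-methoxybenzyl)butyl]-2-(4-benzyloxy-3-methoxybenzyloxy)-3-methoxyphenyl}acetate
Product: 18 methyl (2S,3R)-2-(4-benzyloxy-3-methoxyphenyl)-5-[(2R,3R)-4-acetoxy-2-(acetoxymethyl)-3-(4-benzyloxy-3-methoxybenzyl)butyl]-7-methoxy-2,3-dihydrobenzofuran-3-carboxylate (2,3-cis)
Conditions: Rh2(R-PTTL)4, dirhodium tetrakis[N-phthaloyl-(R)-tert-leucinate] (2 mol %), toluene, -60 °C, slow addition of 17
Reagents that add atoms: none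
Why: Intramolecular 1,5 C-H insertion of the donor/acceptor rhodium carbene into the O-CH2-aryl bond (activated by oxygen and by electron-rich ring D, and the only C-H that gives a five-membered ring) closes ring C at C2-C3; the chiral carboxylate ligands choose between the two diastereotopic hydrogens and so set C2 as S, and the concerted insertion places aryl and ester cis, as is known for this phthalimido catalyst class on aryl benzyl ethers.

Step 12
Reactants: 18 methyl (2S,3R)-2-(4-benzyloxy-3-methoxyphenyl)-5-[(2R,3R)-4-acetoxy-2-(acetoxymethyl)-3-(4-benzyloxy-3-methoxybenzyl)butyl]-7-methoxy-2,3-dihydrobenzofuran-3-carboxylate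
Product: 19 methyl (2S,3S)-2-(4-benzyloxy-3-methoxyphenyl)-5-[(2R,3R)-3-(4-benzyloxy-3-methoxybenzyl)-4-hydroxy-2-(hydroxymethyl)butyl]-7-methoxy-2,3-dihydrobenzofuran-3-carboxylate (2,3-trans)
Conditions: NaOMe (0.5 equiv), MeOH-THF, rt
Reagents that add atoms: none
Why: Methoxide reversibly enolises the ester at C3 and reprotonation should settle on the thermodynamically preferred trans-2,3 ring (C3 set relative to the untouched C2), while the same reagent removes both acetates by Zemplén-type transesterification.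

Step 13
Reactants: 19 methyl (2S,3S)-2-(4-benzyloxy-3-methoxyphenyl)-5-[(2R,3R)-3-(4-benzyloxy-3-methoxybenzyl)-4-hydroxy-2-(hydroxymethyl)butyl]-7-methoxy-2,3-dihydrobenzofuran-3-carboxylate
Product: 20 (2R,3R)-2-(4-benzyloxy-3-methoxybenzyl)-3-{[(2S,3R)-2-(4-benzyloxy-3-methoxyphenyl)-3-(hydroxymethyl)-7-methoxy-2,3-dihydrobenzofuran-5-yl]methyl}butane-1,4-diol
Conditions: LiAlH4 (excess), THF, 0 °C; aqueous NaOH work-up
Reagents that add atoms: none
Why: Hydride reduction of the methyl ester to the primary alcohol touches no stereocentre (the C3 descriptor changes from S to R only through CIP priorities), and benzyl ethers and the dihydrobenzofuran are stable to LiAlH4.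

Step 14
Reactants: 20 (2R,3R)-2-(4-benzyloxy-3-methoxybenzyl)-3-{[(2S,3R)-2-(4-benzyloxy-3-methoxyphenyl)-3-(hydroxymethyl)-7-methoxy-2,3-dihydrobenzofuran-5-yl]methyl}butane-1,4-diol
Product: 21 (2R,3R)-2-(4-hydroxy-3-methoxybenzyl)-3-{[(2S,3R)-2-(4-hydroxy-3-methoxyphenyl)-3-(hydroxymethyl)-7-methoxy-2,3-dihydrobenzofuran-5-yl]methyl}butane-1,4-diol (CNP0256425.1)
Conditions: H2 (1 atm), palladium on carbon (Pd/C, 10 wt %), EtOAc-MeOH, rt, stopped at full conversion
Reagents that add atoms: none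
Why: Heterogeneous hydrogenolysis of the two primary O-benzyl aryl ethers, which should cleave much faster than the hindered, secondary, ring-bound C2-O1 bond under neutral conditions, so ring C and all four stereocentres are kept.

Compound list
1 | eugenol | C=CCc1ccc(O)c(OC)c1 | starting material
2 | 4-allyl-1-(benzyloxy)-2-methoxybenzene | C=CCc1ccc(OCc2ccccc2)c(OC)c1 | intermediate
3 | (4-allyl-2-methoxyphenoxy)triisopropylsilane | C=CCc1ccc(O[Si](C(C)C)(C(C)C)C(C)C)c(OC)c1 | intermediate
4 | (E)-1-(4-benzyloxy-3-methoxyphenyl)-4-(3-methoxy-4-triisopropylsilyloxyphenyl)but-2-ene | COc1cc(C/C=C/Cc2ccc(O[Si](C(C)C)(C(C)C)C(C)C)c(OC)c2)ccc1OCc1ccccc1 | intermediate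
5 | bromochloromethane | ClCBr | starting material
6 | (2R,3R)-2,2'-[1-(4-benzyloxy-3-methoxyphenyl)-4-(3-methoxy-4-triisopropylsilyloxyphenyl)butane-2,3-diyl]bis(1,3,2-benzodioxaborole) | COc1cc(C[C@@H](B2Oc3ccccc3O2)[C@H](B2Oc3ccccc3O2)Cc2ccc(O[Si](C(C)C)(C(C)C)C(C)C)c(OC)c2)ccc1OCc1ccccc1 | intermediate (not isolated)
7 | (2R,3R)-1-(4-benzyloxy-3-methoxyphenyl)-4-(3-methoxy-4-triisopropylsilyloxyphenyl)-2,3-bis(4,4,5,5-tetramethyl-1,3,2-dioxaborolan-2-yl)butane | COc1cc(C[C@@H](B2OC(C)(C)C(C)(C)O2)[C@H](B2OC(C)(C)C(C)(C)O2)Cc2ccc(O[Si](C(C)C)(C(C)C)C(C)C)c(OC)c2)ccc1OCc1ccccc1 | intermediate (not isolated)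
8 | (2R,3R)-1-(4-benzyloxy-3-methoxyphenyl)-4-(3-methoxy-4-triisopropylsilyloxyphenyl)-2,3-bis[(4,4,5,5-tetramethyl-1,3,2-dioxaborolan-2-yl)methyl]butane | COc1cc(C[C@@H](CB2OC(C)(C)C(C)(C)O2)[C@H](CB2OC(C)(C)C(C)(C)O2)Cc2ccc(O[Si](C(C)C)(C(C)C)C(C)C)c(OC)c2)ccc1OCc1ccccc1 | intermediate (not isolated)
9 | (2R,3R)-2-(4-benzyloxy-3-methoxybenzyl)-3-(3-methoxy-4-triisopropylsilyloxybenzyl)butane-1,4-diol | COc1cc(C[C@@H](CO)[C@H](CO)Cc2ccc(O[Si](C(C)C)(C(C)C)C(C)C)c(OC)c2)ccc1OCc1ccccc1 | intermediate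
10 | (2R,3R)-2-(4-benzyloxy-3-methoxybenzyl)-3-(3-methoxy-4-triisopropylsilyloxybenzyl)butane-1,4-diyl diacetate | COc1cc(C[C@@H](COC(C)=O)[C@H](COC(C)=O)Cc2ccc(O[Si](C(C)C)(C(C)C)C(C)C)c(OC)c2)ccc1OCc1ccccc1 | intermediate
11 | (2R,3R)-2-(4-benzyloxy-3-methoxybenzyl)-3-(4-hydroxy-3-methoxybenzyl)butane-1,4-diyl diacetate | COc1cc(C[C@@H](COC(C)=O)[C@H](COC(C)=O)Cc2ccc(O)c(OC)c2)ccc1OCc1ccccc1 | intermediate
12 | (2R,3R)-2-(4-benzyloxy-3-methoxybenzyl)-3-(4-hydroxy-3-iodo-5-methoxybenzyl)butane-1,4-diyl diacetate | COc1cc(C[C@@H](COC(C)=O)[C@H](COC(C)=O)Cc2cc(I)c(O)c(OC)c2)ccc1OCc1ccccc1 | intermediate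
13 | 4-benzyloxy-3-methoxybenzyl alcohol (commercial) | COc1cc(CO)ccc1OCc1ccccc1 | starting material
14 | (2R,3R)-2-(4-benzyloxy-3-methoxybenzyl)-3-[4-(4-benzyloxy-3-methoxybenzyloxy)-3-iodo-5-methoxybenzyl]butane-1,4-diyl diacetate | COc1cc(C[C@@H](COC(C)=O)[C@H](COC(C)=O)Cc2cc(I)c(OCc3ccc(OCc4ccccc4)c(OC)c3)c(OC)c2)ccc1OCc1ccccc1 | intermediate
15 | methyl bromoacetate | COC(=O)CBr | starting material
16 | methyl 2-{5-[(2R,3R)-4-acetoxy-2-(acetoxymethyl)-3-(4-benzyloxy-3-methoxybenzyl)butyl]-2-(4-benzyloxy-3-methoxybenzyloxy)-3-methoxyphenyl}acetate | COc1cc(C[C@@H](COC(C)=O)[C@H](COC(C)=O)Cc2cc(CC(=O)OC)c(OCc3ccc(OCc4ccccc4)c(OC)c3)c(OC)c2)ccc1OCc1ccccc1 | intermediate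
17 | methyl 2-diazo-2-{5-[(2R,3R)-4-acetoxy-2-(acetoxymethyl)-3-(4-benzyloxy-3-methoxybenzyl)butyl]-2-(4-benzyloxy-3-methoxybenzyloxy)-3-methoxyphenyl}acetate | COc1cc(C[C@@H](COC(C)=O)[C@H](COC(C)=O)Cc2cc(C(=[N+]=[N-])C(=O)OC)c(OCc3ccc(OCc4ccccc4)c(OC)c3)c(OC)c2)ccc1OCc1ccccc1 | intermediate
18 | methyl (2S,3R)-2-(4-benzyloxy-3-methoxyphenyl)-5-[(2R,3R)-4-acetoxy-2-(acetoxymethyl)-3-(4-benzyloxy-3-methoxybenzyl)butyl]-7-methoxy-2,3-dihydrobenzofuran-3-carboxylate (cis) | COc1cc(C[C@@H](COC(C)=O)[C@H](COC(C)=O)Cc2cc(OC)c3c(c2)[C@@H](C(=O)OC)[C@@H](c2ccc(OCc4ccccc4)c(OC)c2)O3)ccc1OCc1ccccc1 | intermediate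
19 | methyl (2S,3S)-2-(4-benzyloxy-3-methoxyphenyl)-5-[(2R,3R)-3-(4-benzyloxy-3-methoxybenzyl)-4-hydroxy-2-(hydroxymethyl)butyl]-7-methoxy-2,3-dihydrobenzofuran-3-carboxylate (trans) | COc1cc(C[C@@H](CO)[C@H](CO)Cc2cc(OC)c3c(c2)[C@H](C(=O)OC)[C@@H](c2ccc(OCc4ccccc4)c(OC)c2)O3)ccc1OCc1ccccc1 | intermediate
20 | (2R,3R)-2-(4-benzyloxy-3-methoxybenzyl)-3-{[(2S,3R)-2-(4-benzyloxy-3-methoxyphenyl)-3-(hydroxymethyl)-7-methoxy-2,3-dihydrobenzofuran-5-yl]methyl}butane-1,4-diol | COc1cc(C[C@@H](CO)[C@H](CO)Cc2cc(OC)c3c(c2)[C@H](CO)[C@@H](c2ccc(OCc4ccccc4)c(OC)c2)O3)ccc1OCc1ccccc1 | intermediate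
21 | (2R,3R)-2-(4-hydroxy-3-methoxybenzyl)-3-{[(2S,3R)-2-(4-hydroxy-3-methoxyphenyl)-3-(hydroxymethyl)-7-methoxy-2,3-dihydrobenzofuran-5-yl]methyl}butane-1,4-diol | COc1cc(C[C@@H](CO)[C@H](CO)Cc2cc(OC)c3c(c2)[C@H](CO)[C@@H](c2ccc(O)c(OC)c2)O3)ccc1O | target

Total step count: 14.
Longest linear sequence: 13 steps (eugenol, step 1 or step 2, then steps 3 to 14).

Steps most likely to fail

Step 4. The rhodium diboration may show weak enantioface discrimination on this doubly benzylic alkene, or β-hydride elimination may move the double bond. The second CH2 insertion may also stall at the crowded vicinal bis(boronate). The fallback sets out from 3 and 13 and comes back at 9, building the two stereocentres one after the other by auxiliary and substrate control. Hydroboration-oxidation of 3 (9-BBN, then H2O2, NaOH) gives 3-(3-methoxy-4-triisopropylsilyloxyphenyl)propan-1-ol F1. Oxidation (TEMPO, PhI(OAc)2, MeCN-H2O) gives 3-(3-methoxy-4-triisopropylsilyloxyphenyl)propanoic acid F2. Its pivaloyl mixed anhydride acylates lithiated (S)-4-benzyloxazolidin-2-one to give (S)-4-benzyl-3-[3-(3-methoxy-4-triisopropylsilyloxyphenyl)propanoyl]oxazolidin-2-one F3. Evans alkylation (NaHMDS, tert-butyl bromoacetate, THF, -78 °C) sets the b3 centre in tert-butyl (R)-4-[(S)-4-benzyl-2-oxooxazolidin-3-yl]-3-(3-methoxy-4-triisopropylsilyloxybenzyl)-4-oxobutanoate F4. LiBH4 removes the auxiliary to give tert-butyl (R)-4-hydroxy-3-(3-methoxy-4-triisopropylsilyloxybenzyl)butanoate F5. Catalytic TsOH in warm toluene closes this to (R)-4-(3-methoxy-4-triisopropylsilyloxybenzyl)dihydrofuran-2(3H)-one F6. Compound 13 and PBr3 give 4-benzyloxy-3-methoxybenzyl bromide F7. The lithium enolate of F6 (LiHMDS, THF, -78 °C) is alkylated by F7 anti to the existing substituent to give (3R,4R)-3-(4-benzyloxy-3-methoxybenzyl)-4-(3-methoxy-4-triisopropylsilyloxybenzyl)dihydrofuran-2(3H)-one F8. LiAlH4 at 0 °C reduces F8 to diol 9.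

Step 11. Facial selection by the catalyst alone may be eroded by the ortho-methoxy group or the remote chain, giving a C2 diastereomer that is hard to separate, and carbene dimerisation may compete. The fallback sets out from 14 and comes back at 20, moving part of the control into the substrate through a lactamide ester auxiliary, a known matched pairing that gives the trans ring directly. Ethyl (S)-lactate and pyrrolidine give (S)-2-hydroxy-1-(pyrrolidin-1-yl)propan-1-one F9. Bromoacetyl bromide and pyridine convert it into (S)-1-oxo-1-(pyrrolidin-1-yl)propan-2-yl bromoacetate F10. The zinc reagent of F10 is coupled with 14 under the palladium conditions of step 9 to give the (S)-lactamide ester analogue of 16 F11. Diazo transfer as in step 10 gives the (S)-lactamide aryldiazoacetate F12. The matched enantiomer of Rh2(DOSP)4, dirhodium tetrakis[N-(4-dodecylphenylsulfonyl)prolinate], in CH2Cl2 should then give the trans-(2S,3S)-dihydrobenzofuran lactamide ester F13. LiAlH4 cleaves the auxiliary ester and both acetates in one operation to give 20.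

Step 3. The metathesis may give a near-statistical product distribution, incomplete E selectivity and allyl-to-propenyl migration with loss of a carbon, and any Z isomer carried forward would end as the erythro diol. The fallback sets out from 2 and 3 and comes back at 4, making the alkene by a directed olefination without homodimers. Ozonolysis of 3 with NaBH4 work-up gives 2-(3-methoxy-4-triisopropylsilyloxyphenyl)ethanol F14. Mitsunobu thioetherification with 1-phenyl-1H-tetrazole-5-thiol gives 5-{[2-(3-methoxy-4-triisopropylsilyloxyphenyl)ethyl]sulfanyl}-1-phenyl-1H-tetrazole F15. Oxidation with (NH4)6Mo7O24 and H2O2 in EtOH gives 5-{[2-(3-methoxy-4-triisopropylsilyloxyphenyl)ethyl]sulfonyl}-1-phenyl-1H-tetrazole F16. Ozonolysis of 2 with PPh3 work-up gives 2-(4-benzyloxy-3-methoxyphenyl)acetaldehyde F17. Julia-Kocienski olefination (KHMDS, DME, -60 °C) of F16 with F17 should give 4 with the E preference typical of that reaction.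

Further compounds
F1 | step 4 | 3-(3-methoxy-4-triisopropylsilyloxyphenyl)propan-1-ol | COc1cc(CCCO)ccc1O[Si](C(C)C)(C(C)C)C(C)C
F2 | step 4 | 3-(3-methoxy-4-triisopropylsilyloxyphenyl)propanoic acid | COc1cc(CCC(=O)O)ccc1O[Si](C(C)C)(C(C)C)C(C)C
F3 | step 4 | (S)-4-benzyl-3-[3-(3-methoxy-4-triisopropylsilyloxyphenyl)propanoyl]oxazolidin-2-one | COc1cc(CCC(=O)N2[C@@H](Cc3ccccc3)COC2=O)ccc1O[Si](C(C)C)(C(C)C)C(C)C
F4 | step 4 | tert-butyl (R)-4-[(S)-4-benzyl-2-oxooxazolidin-3-yl]-3-(3-methoxy-4-triisopropylsilyloxybenzyl)-4-oxobutanoate | CC(C)(C)OC(=O)C[C@@H](Cc1ccc(O[Si](C(C)C)(C(C)C)C(C)C)c(OC)c1)C(=O)N1[C@@H](Cc2ccccc2)COC1=O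
F5 | step 4 | tert-butyl (R)-4-hydroxy-3-(3-methoxy-4-triisopropylsilyloxybenzyl)butanoate | CC(C)(C)OC(=O)C[C@@H](Cc1ccc(O[Si](C(C)C)(C(C)C)C(C)C)c(OC)c1)CO
F6 | step 4 | (R)-4-(3-methoxy-4-triisopropylsilyloxybenzyl)dihydrofuran-2(3H)-one | O=C1C[C@@H](Cc2ccc(O[Si](C(C)C)(C(C)C)C(C)C)c(OC)c2)CO1
F7 | step 4 | 4-benzyloxy-3-methoxybenzyl bromide | COc1cc(CBr)ccc1OCc1ccccc1
F8 | step 4 | (3R,4R)-3-(4-benzyloxy-3-methoxybenzyl)-4-(3-methoxy-4-triisopropylsilyloxybenzyl)dihydrofuran-2(3H)-one | COc1cc(C[C@@H](C(=O)OC2)[C@H]2Cc2ccc(O[Si](C(C)C)(C(C)C)C(C)C)c(OC)c2)ccc1OCc1ccccc1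
F9 | step 11 | (S)-2-hydroxy-1-(pyrrolidin-1-yl)propan-1-one | C[C@H](O)C(=O)N1CCCC1
F10 | step 11 | (S)-1-oxo-1-(pyrrolidin-1-yl)propan-2-yl bromoacetate | C[C@H](OC(=O)CBr)C(=O)N1CCCC1
F11 | step 11 | (S)-1-oxo-1-(pyrrolidin-1-yl)propan-2-yl 2-{5-[(2R,3R)-4-acetoxy-2-(acetoxymethyl)-3-(4-benzyloxy-3-methoxybenzyl)butyl]-2-(4-benzyloxy-3-methoxybenzyloxy)-3-methoxyphenyl}acetate | COc1cc(C[C@@H](COC(C)=O)[C@H](COC(C)=O)Cc2cc(CC(=O)O[C@@H](C)C(=O)N3CCCC3)c(OCc3ccc(OCc4ccccc4)c(OC)c3)c(OC)c2)ccc1OCc1ccccc1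
F12 | step 11 | (S)-1-oxo-1-(pyrrolidin-1-yl)propan-2-yl 2-diazo-2-{5-[(2R,3R)-4-acetoxy-2-(acetoxymethyl)-3-(4-benzyloxy-3-methoxybenzyl)butyl]-2-(4-benzyloxy-3-methoxybenzyloxy)-3-methoxyphenyl}acetate | COc1cc(C[C@@H](COC(C)=O)[C@H](COC(C)=O)Cc2cc(C(=[N+]=[N-])C(=O)O[C@@H](C)C(=O)N3CCCC3)c(OCc3ccc(OCc4ccccc4)c(OC)c3)c(OC)c2)ccc1OCc1ccccc1
F13 | step 11 | (S)-1-oxo-1-(pyrrolidin-1-yl)propan-2-yl (2S,3S)-2-(4-benzyloxy-3-methoxyphenyl)-5-[(2R,3R)-4-acetoxy-2-(acetoxymethyl)-3-(4-benzyloxy-3-methoxybenzyl)butyl]-7-methoxy-2,3-dihydrobenzofuran-3-carboxylate (trans) | COc1cc(C[C@@H](COC(C)=O)[C@H](COC(C)=O)Cc2cc(OC)c3c(c2)[C@H](C(=O)O[C@@H](C)C(=O)N2CCCC2)[C@@H](c2ccc(OCc4ccccc4)c(OC)c2)O3)ccc1OCc1ccccc1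
F14 | step 3 | 2-(3-methoxy-4-triisopropylsilyloxyphenyl)ethanol | COc1cc(CCO)ccc1O[Si](C(C)C)(C(C)C)C(C)C
F15 | step 3 | 5-{[2-(3-methoxy-4-triisopropylsilyloxyphenyl)ethyl]sulfanyl}-1-phenyl-1H-tetrazole | COc1cc(CCSc2nnnn2-c2ccccc2)ccc1O[Si](C(C)C)(C(C)C)C(C)C
F16 | step 3 | 5-{[2-(3-methoxy-4-triisopropylsilyloxyphenyl)ethyl]sulfonyl}-1-phenyl-1H-tetrazole | COc1cc(CCS(=O)(=O)c2nnnn2-c2ccccc2)ccc1O[Si](C(C)C)(C(C)C)C(C)C
F17 | step 3 | 2-(4-benzyloxy-3-methoxyphenyl)acetaldehyde | COc1cc(CC=O)ccc1OCc1ccccc1
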